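Green and grey were charged at the same equivalents and mol%, with grey only 1.50 times as concentrated, and that pair yields the number to carry to the flask.

| setting | green | grey | ochre | flask |
|---|---|---|---|---|
| starting material | 0.050 M | 0.075 M | 0.10 M | 0.10 M |
| second substrate | 2 equiv | 2 equiv | 2 equiv | 2.00 equiv |
| free catalyst | 7 mol% | 7 mol% | 14 mol% | 7 mol% |
| remark | run made earlier | run made earlier | run made earlier |  |

| run | time / min | target / % |
|---|---|---|
| green | 20.0 | 26.2 |
| green | 40.0 | 41.7 |
| green | 50.0 | 48.1 |
| green | 80.0 | 58.5 |
| grey | 20.0 | 30.1 |
| grey | 40.0 | 43.0 |
| grey | 50.0 | 48.2 |
| grey | 80.0 | 60.6 |
| ochre | 10.0 | 36.2 |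
| ochre | 25.0 | 57.0 |
| ochre | 50.0 | 71.6 |
| ochre | 80.0 | 76.0 |

(standard deviation of a reading: 1 percentage point)

1. apparent order in second substrate when 20% of the starting material are converted (percent change of the rate of making target for one percent more second substrate charged)
2. apparent order in free catalyst when 20% of the starting material are converted (percent change of the rate of making target for one percent more free catalyst charged)

1. The bench rule says that if the total order is one, percent-against-time curves of scaled charges coincide. At 50.0 min they do, with green at 48.1% and grey at 48.2%.
2. The rule stops working early. At 20.0 min grey leads green by a ratio of 1.15, a gap of 3.9 percentage points against a scatter of 1 point.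
3. Define the early total order as the percent change of rate for one percent more of every charge together. Read over the first 20.0 min, it is one plus the ln of that ratio over the ln of the concentration ratio: 1.34, a reading that carries their scatter.
4. Ochre reaches 57.0% at 25.0 min and green reaches 58.5% at 80.0 min, so ochre runs about 3.20 times as fast. Ochre has twice the concentration and twice the loading. Taking the doublings in that factor and subtracting the total order less one, my catalyst order is 1.34.
5. That leaves 0.00641, as a reading, for both substrates together, and these runs show only the sum, since the equivalents never changed. Second substrate outnumbers catalyst 28.6 to one. My assumption is a fast binding equilibrium that holds most of the catalyst, with free catalyst inversely proportional to c(second substrate). Assuming also order one in starting material, I commit to −0.994 in second substrate.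
6. The forecast gives 0.2 in second substrate and 1.2 in free catalyst, saying “its order is poorly fixed”. It differs from my reckoning on both, most in second substrate.

    second substrate + free catalyst ⇌ catalyst intermediate B (K = 270 L mol⁻¹, k = 5.40 L mol⁻¹ min⁻¹)
    starting material + free catalyst ⇌ catalyst intermediate A (K = 6.90 L mol⁻¹, k = 160 L mol⁻¹ min⁻¹)
    catalyst intermediate A → free catalyst + target (k = 2.30 min⁻¹)
    2 starting material → homo dimer (k = 0.180 L mol⁻¹ min⁻¹)
    catalyst intermediate B → free catalyst + second product (k = 0.260 min⁻¹)

The flask gives 1.2 in free catalyst, which the forecast met, and −0.94 in second substrate, below the forecast. Held against 1.34, the reading from green and grey over their first 20.0 min, these leave a remainder of 1.08 for starting material. On the ochre run, 1.34 with that catalyst order gives a factor of 2.91 over green, where the readings gave 3.20. In the flask, free catalyst enters catalyst intermediate B at 65 h⁻¹ with second substrate as charged, faster than intermediate B turns over at 16 h⁻¹, and at 0.200 h this resting state holds 72.1% of the catalyst against 20.8% free.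

The numbers in the tables are calculated for substances that don't exist.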